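**Retrosynthetic overview**
1. Numbering follows the target (ring C1–C6, exocyclic CH2 = C7). Acetonide cleavage, benzoylation of O7 and reduction of a C7 aldehyde and a C4 ketone lead back to a bicyclic enone aldehyde.
2. Feature used: with C4 as a ketone, the carbocycle is a cyclohex-2-enone. It divides into a four-carbon 1-methoxy-3-silyloxy diene (C6–C5–C4–C3, C3 benzoate in place) and a two-carbon ene unit C1=C2, whose cis oxygens O1/O2 sit in one 2,2-dimethyl-1,3-dioxole ring and whose C7 is a formyl group.
3. Key disconnection: C6–C1 and C2–C3, formed together in an enantioselective [4+2] union of the two achiral pieces on a copper bis(oxazoline) catalyst. This closes the only carbocycle; the dioxole ring, made beforehand, ends as the acetonide.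
4. The diene comes from 4-methoxybut-3-en-2-one (α'-benzoyloxylation, then silyl enol ether). The dienophile comes from methyl glycerate acetonide, dehydrogenated at the ester level because the free aldehyde would not survive selenenylation and peroxide; ester → alcohol → aldehyde follows.

Key step: step 6

Assumption: the sense of induction is assigned from the square-planar chelate model of the copper complex of (S,S)-t-Bu-box (2,2'-(propane-2,2-diyl)bis[(4S)-4-tert-butyl-4,5-dihydrooxazole]); should the antipode form, the (R,R) ligand is used and nothing else changes.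

**Route**

Step 1
Reactants: 1 (E)-4-methoxybut-3-en-2-one; 2 benzoic acid (excess)
Product: 3 (E)-4-methoxy-2-oxobut-3-en-1-yl benzoate
Conditions: Mn(OAc)3·2H2O, benzene, reflux (Dean–Stark)
Reagents that add atoms: none
Why: Mn(OAc)3-mediated α'-acyloxylation of an enone, in which the trivalent-manganese enolate of the methyl ketone is oxidised and takes up a benzoate ligand; the methyl group is the only enolisable position and the (E)-enol ether is left alone under these non-aqueous conditions.

Step 2
Reactants: 3 (E)-4-methoxy-2-oxobut-3-en-1-yl benzoate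
Product: 4 (1E,3Z)-4-benzoyloxy-1-methoxy-3-(trimethylsilyloxy)buta-1,3-diene
Conditions: Me3SiOTf, Et3N, Et2O, 0 °C
Reagents that add atoms: trimethylsilyl trifluoromethanesulfonate, C[Si](C)(C)OS(=O)(=O)C(F)(F)F
Why: Soft enolisation and O-silylation of the α-benzoyloxy ketone on its only enolisable side should give the silyl enol ether with the (Z) geometry usual for α-acyloxy ketones, the benzoate cis to the silyloxy group and pointing outward in the s-cis diene.

Step 3
Reactants: 5 methyl (R)-2,2-dimethyl-1,3-dioxolane-4-carboxylate
Product: 8 methyl 2,2-dimethyl-1,3-dioxole-4-carboxylate, via α-phenylselanyl ester 6 (not isolated), via selenoxide 7 (not isolated)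
Conditions: LiN(i-Pr)2, THF, −78 °C; PhSeBr, −78 °C; then 30% H2O2, 0 °C → rt (one flask)
Reagents that add atoms: none
Why: Ester enolate α-selenenylation, oxidation and selenoxide syn-elimination (Reich–Sharpless dehydrogenation): the ring C–O bond lies in the nodal plane of the exocyclic enolate, which should hold back β-elimination at −78 °C, the only β-hydrogens of 7 are on the ring CH2 so that elimination can only give the endocyclic double bond, and the diisopropylamine present scavenges benzeneselenenic acid; the stereocentre of 5 is lost, so either enantiomer or the racemate serves.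

Step 4
Reactants: 8 methyl 2,2-dimethyl-1,3-dioxole-4-carboxylate
Product: 9 (2,2-dimethyl-1,3-dioxol-4-yl)methanol
Conditions: i-Bu2AlH (2.2 equiv), CH2Cl2, −78 °C; Rochelle salt work-up
Reagents that add atoms: none
Why: 1,2-Reduction of an α,β-unsaturated ester to the allylic alcohol by i-Bu2AlH, with a non-acidic work-up that spares the enol acetal.

Step 5
Reactants: 9 (2,2-dimethyl-1,3-dioxol-4-yl)methanol
Product: 10 2,2-dimethyl-1,3-dioxole-4-carbaldehyde
Conditions: MnO2 (activated, excess), CH2Cl2, rt; filtered and used at once as the CH2Cl2 solution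
Reagents that add atoms: none
Why: MnO2 oxidation of an allylic alcohol to the enal under neutral, heterogeneous conditions, so that the volatile and acid-sensitive aldehyde needs only a filtration.

Step 6
Reactants: 4 (1E,3Z)-4-benzoyloxy-1-methoxy-3-(trimethylsilyloxy)buta-1,3-diene; 10 2,2-dimethyl-1,3-dioxole-4-carbaldehyde
Product: 12 (1R,2S,3S)-3-benzoyloxy-1,2-(isopropylidenedioxy)-4-oxocyclohex-5-ene-1-carbaldehyde, via silyl enol ether cycloadduct 11 (not isolated)
Conditions: Cu(OTf)2 (10 mol%), (S,S)-t-Bu-box (11 mol%), 4 Å MS, CH2Cl2, −78 → −20 °C; then CF3CO2H, 0 °C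
Reagents that add atoms: none
Why: Proposed new method: divalent copper in the Cu(OTf)2–bis(oxazoline) complex binds the formyl oxygen and the dioxole oxygen on the formyl-bearing carbon of 10 in a five-membered chelate, which makes the push–pull enal a vinylogous oxocarbenium ion electrophilic at the O-bearing CH (future C2); the silyl-enol-ether terminus of 4 (future C3) bonds there and the methoxy-bearing terminus (future C6) bonds to the formyl-bearing carbon (future C1), closing the six-membered carbocycle by a concerted but asynchronous [4+2] cycloaddition (at the stepwise limit a Mukaiyama–Michael addition followed by 6-(enolexo)-exo-trig capture of the oxocarbenium ion by the copper enolate), after which CF3CO2H cleaves the silyl enol ether of 11 and eliminates methanol to give the enone. The closest known reaction types are the Lewis-acid-catalysed enantioselective Diels–Alder reactions of 1-alkoxy-3-silyloxy dienes with α-oxygenated acroleins and the copper bis(oxazoline)-catalysed cycloadditions of two-point-binding carbonyl compounds; what is new is a dienophile that also carries a donor oxygen on its β-carbon. C1 and C2 are created together: the cis relationship of their oxygens is fixed by the dioxole ring, and their absolute configuration by the ligand, whose tert-butyl group next to the chelated alkene shields one face so that the diene should add to the Si face of the formyl-bearing carbon. C3 follows from the endo approach (formyl group under the diene) of the outward-pointing (3Z)-benzoyloxy terminus, which places the benzoate trans to O2 and cis to C7; because C3 is α to the new ketone, an exo-derived epimer can be equilibrated with catalytic Et3N to this pseudo-equatorial benzoate, and the C6 methoxy stereocentre of 11 is lost on elimination. The step needs addition across the C=C bond of 10 and not hetero-Diels–Alder or aldol addition at the formyl C=O, the regiochemistry C3–C2/C6–C1, and enantioface control: the first two rest on the ring oxygen at the β-carbon, which should move the electrophilic site of the chelated enal from the formyl carbon to C2, together with the polarisation of the 1-methoxy-3-silyloxy diene, and the third on the rigid two-point chelate.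

Step 7
Reactants: 12 (1R,2S,3S)-3-benzoyloxy-1,2-(isopropylidenedioxy)-4-oxocyclohex-5-ene-1-carbaldehyde
Product: 13 [(1S,2S,3R,4S)-3-benzoyloxy-4-hydroxy-1,2-(isopropylidenedioxy)cyclohex-5-en-1-yl]methanol
Conditions: NaBH4 (excess), CeCl3·7H2O, MeOH, −78 → −20 °C; AcOH quench
Reagents that add atoms: none
Why: Luche reduction, in which NaBH4/CeCl3 reduces the aldehyde to the primary alcohol and the enone carbonyl in the 1,2-sense without touching the benzoate, the weakly acidic cerium medium holding back deformylation and benzoate migration; C4 is set by axial hydride attack on the half-chair enone, anti to the pseudo-axial C3–H and on the convex face opposite the acetonide, which should give the pseudo-equatorial 4β-alcohol trans to the 3α-benzoate.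

Step 8
Reactants: 13 [(1S,2S,3R,4S)-3-benzoyloxy-4-hydroxy-1,2-(isopropylidenedioxy)cyclohex-5-en-1-yl]methanol
Product: 14 [(1S,2S,3R,4S)-3-benzoyloxy-4-hydroxy-1,2-(isopropylidenedioxy)cyclohex-5-en-1-yl]methyl benzoate
Conditions: BzCl (1.05 equiv), 2,4,6-collidine, CH2Cl2, −78 → −20 °C
Reagents that add atoms: benzoyl chloride, O=C(Cl)c1ccccc1
Why: Kinetic acylation of a primary alcohol beside a secondary one with an acid chloride and a hindered pyridine base at low temperature; the secondary allylic C4–OH is flanked by the C3 benzoate and should react far more slowly.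

Step 9
Reactants: 14 [(1S,2S,3R,4S)-3-benzoyloxy-4-hydroxy-1,2-(isopropylidenedioxy)cyclohex-5-en-1-yl]methyl benzoate
Product: 15 [(1S,2S,3R,4S)-3-benzoyloxy-1,2,4-trihydroxycyclohex-5-en-1-yl]methyl benzoate (the target)
Conditions: CF3CO2H–H2O (9:1), CH2Cl2, 0 °C
Reagents that add atoms: none
Why: Acid-catalysed hydrolysis of the isopropylidene ketal; the benzoates and the allylic alcohol should be stable to cold aqueous trifluoroacetic acid and no stereocentre is touched.

**Compound list**
1 | (E)-4-methoxybut-3-en-2-one | CO/C=C/C(C)=O | starting material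
2 | benzoic acid | O=C(O)c1ccccc1 | starting material
3 | (E)-4-methoxy-2-oxobut-3-en-1-yl benzoate | CO/C=C/C(=O)COC(=O)c1ccccc1 | intermediate
4 | (1E,3Z)-4-benzoyloxy-1-methoxy-3-(trimethylsilyloxy)buta-1,3-diene | CO/C=C/C(O[Si](C)(C)C)=C/OC(=O)c1ccccc1 | intermediate
5 | methyl (R)-2,2-dimethyl-1,3-dioxolane-4-carboxylate | COC(=O)[C@H]1COC(C)(C)O1 | starting material
6 | methyl 2,2-dimethyl-4-(phenylselanyl)-1,3-dioxolane-4-carboxylate (racemic) | COC(=O)C1([Se]c2ccccc2)COC(C)(C)O1 | intermediate
7 | methyl 2,2-dimethyl-4-(phenylseleninyl)-1,3-dioxolane-4-carboxylate (diastereomer mixture) | COC(=O)C1([Se](=O)c2ccccc2)COC(C)(C)O1 | intermediate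
8 | methyl 2,2-dimethyl-1,3-dioxole-4-carboxylate | COC(=O)C1=COC(C)(C)O1 | intermediate
9 | (2,2-dimethyl-1,3-dioxol-4-yl)methanol | OCC1=COC(C)(C)O1 | intermediate
10 | 2,2-dimethyl-1,3-dioxole-4-carbaldehyde | O=CC1=COC(C)(C)O1 | intermediate
11 | (1R,2S,3S,6S)-3-benzoyloxy-1,2-(isopropylidenedioxy)-6-methoxy-4-(trimethylsilyloxy)cyclohex-4-ene-1-carbaldehyde | O=C[C@@]1(OC(C)(C)O2)[C@@H](OC)C=C(O[Si](C)(C)C)[C@@H](OC(=O)c3ccccc3)[C@@H]12 | intermediate
12 | (1R,2S,3S)-3-benzoyloxy-1,2-(isopropylidenedioxy)-4-oxocyclohex-5-ene-1-carbaldehyde | O=C[C@@]1(OC(C)(C)O2)C=CC(=O)[C@@H](OC(=O)c3ccccc3)[C@@H]12 | intermediate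
13 | [(1S,2S,3R,4S)-3-benzoyloxy-4-hydroxy-1,2-(isopropylidenedioxy)cyclohex-5-en-1-yl]methanol | OC[C@@]1(OC(C)(C)O2)C=C[C@H](O)[C@@H](OC(=O)c3ccccc3)[C@@H]12 | intermediate
14 | [(1S,2S,3R,4S)-3-benzoyloxy-4-hydroxy-1,2-(isopropylidenedioxy)cyclohex-5-en-1-yl]methyl benzoate | O=C(OC[C@@]1(OC(C)(C)O2)C=C[C@H](O)[C@@H](OC(=O)c3ccccc3)[C@@H]12)c1ccccc1 | intermediate
15 | [(1S,2S,3R,4S)-3-benzoyloxy-1,2,4-trihydroxycyclohex-5-en-1-yl]methyl benzoate (1α-benzoyloxymethyl-3α-benzoyloxycyclohex-5-en-1β,2β,4β-triol) | O=C(OC[C@@]1(O)C=C[C@H](O)[C@@H](OC(=O)c2ccccc2)[C@@H]1O)c1ccccc1 | target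

**Totals**
Total step count: 9 (two for the diene, three for the dienophile, four from the union onward).
Longest linear sequence: 7 steps (steps 3, 4, 5, 6, 7, 8, 9 from compound 5).

**Steps most likely to fail**

1. Step 6. The diene may add to the formyl C=O (hetero-Diels–Alder or Mukaiyama aldol) instead of the C=C bond, the donor-substituted dienophile may be too weakly electrophilic for turnover, or enantioface discrimination may be poor. Fallback by known chemistry, setting out from benzoic acid 2 and coming back at 15: 2 is esterified with commercial 4-hydroxybenzyl alcohol under Mitsunobu conditions (PPh3, DIAD, THF) to give 4-hydroxybenzyl benzoate F1. Oxidative dearomatisation (PhI(OAc)2, MeCN–H2O, 0 °C) should give the achiral p-quinol (1-hydroxy-4-oxocyclohexa-2,5-dien-1-yl)methyl benzoate F2. A chiral BINOL-phosphoric-acid-catalysed hemiacetalisation and intramolecular oxa-Michael cascade with isobutyraldehyde, a known enantioselective desymmetrisation of p-quinols (catalyst antipode chosen for the 1S,2S sense), should then give the cis-fused dioxolane enone [(1S,2S)-1,2-(2-methylpropylidenedioxy)-4-oxocyclohex-5-en-1-yl]methyl benzoate F3, which carries O1 and O2 cis. Mn(OAc)3 with benzoic acid 2 (the reaction type of step 1) should introduce the α'-benzoate from the convex face to give [(1S,2S,3S)-3-benzoyloxy-1,2-(2-methylpropylidenedioxy)-4-oxocyclohex-5-en-1-yl]methyl benzoate F4. Luche reduction as in step 7 should give [(1S,2S,3R,4S)-3-benzoyloxy-4-hydroxy-1,2-(2-methylpropylidenedioxy)cyclohex-5-en-1-yl]methyl benzoate F5, and aqueous CF3CO2H removes the acetal to give 15.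

2. Step 3. The lithium enolate may fragment by β-elimination of the ring oxygen before it is selenenylated, and benzeneselenenic acid or peroxide may add back to the electron-rich dioxole during the elimination. Fallback, setting out from 5 and coming back at 8: 5 is deprotonated in the presence of Me3SiCl (LiN(i-Pr)2, internal quench, THF, −78 °C) so that the enolate is trapped as it forms, giving the silyl ketene acetal [(2,2-dimethyl-1,3-dioxolan-4-ylidene)(methoxy)methoxy]trimethylsilane F6. Saegusa–Ito dehydrosilylation with Pd(OAc)2 in MeCN at room temperature should then give 8 without selenium or peroxide.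

3. Step 7. Hydride may be delivered to the wrong face of C4, and base-induced benzoate migration from O3 to O4 may follow. Fallback, setting out from 12 and coming back at 14: if the reduction gives mainly the 4α-alcohol [(1S,2S,3R,4R)-3-benzoyloxy-4-hydroxy-1,2-(isopropylidenedioxy)cyclohex-5-en-1-yl]methanol F7, this is benzoylated at the primary hydroxyl as in step 8 to give [(1S,2S,3R,4R)-3-benzoyloxy-4-hydroxy-1,2-(isopropylidenedioxy)cyclohex-5-en-1-yl]methyl benzoate F8. Mitsunobu inversion at C4 with chloroacetic acid (PPh3, DIAD, toluene, 0 °C) should give [(1S,2S,3R,4S)-3-benzoyloxy-4-(chloroacetoxy)-1,2-(isopropylidenedioxy)cyclohex-5-en-1-yl]methyl benzoate F9. Thiourea with NaHCO3 in EtOH then removes the chloroacetate in the presence of the benzoates to give 14.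

**Further compounds**
F1 | step 6 | 4-hydroxybenzyl benzoate | O=C(OCc1ccc(O)cc1)c1ccccc1
F2 | step 6 | (1-hydroxy-4-oxocyclohexa-2,5-dien-1-yl)methyl benzoate | O=C(OCC1(O)C=CC(=O)C=C1)c1ccccc1
F3 | step 6 | [(1S,2S)-1,2-(2-methylpropylidenedioxy)-4-oxocyclohex-5-en-1-yl]methyl benzoate (acetal carbon: either epimer, removed at the end) | O=C(OC[C@@]1(OC(C(C)C)O2)C=CC(=O)C[C@@H]12)c1ccccc1
F4 | step 6 | [(1S,2S,3S)-3-benzoyloxy-1,2-(2-methylpropylidenedioxy)-4-oxocyclohex-5-en-1-yl]methyl benzoate | O=C(OC[C@@]1(OC(C(C)C)O2)C=CC(=O)[C@@H](OC(=O)c3ccccc3)[C@@H]12)c1ccccc1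
F5 | step 6 | [(1S,2S,3R,4S)-3-benzoyloxy-4-hydroxy-1,2-(2-methylpropylidenedioxy)cyclohex-5-en-1-yl]methyl benzoate | O=C(OC[C@@]1(OC(C(C)C)O2)C=C[C@H](O)[C@@H](OC(=O)c3ccccc3)[C@@H]12)c1ccccc1
F6 | step 3 | [(2,2-dimethyl-1,3-dioxolan-4-ylidene)(methoxy)methoxy]trimethylsilane | COC(O[Si](C)(C)C)=C1COC(C)(C)O1
F7 | step 7 | [(1S,2S,3R,4R)-3-benzoyloxy-4-hydroxy-1,2-(isopropylidenedioxy)cyclohex-5-en-1-yl]methanol | OC[C@@]1(OC(C)(C)O2)C=C[C@@H](O)[C@@H](OC(=O)c3ccccc3)[C@@H]12
F8 | step 7 | [(1S,2S,3R,4R)-3-benzoyloxy-4-hydroxy-1,2-(isopropylidenedioxy)cyclohex-5-en-1-yl]methyl benzoate | O=C(OC[C@@]1(OC(C)(C)O2)C=C[C@@H](O)[C@@H](OC(=O)c3ccccc3)[C@@H]12)c1ccccc1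
F9 | step 7 | [(1S,2S,3R,4S)-3-benzoyloxy-4-(chloroacetoxy)-1,2-(isopropylidenedioxy)cyclohex-5-en-1-yl]methyl benzoate | O=C(OC[C@@]1(OC(C)(C)O2)C=C[C@H](OC(=O)CCl)[C@@H](OC(=O)c3ccccc3)[C@@H]12)c1ccccc1
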